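All runs come from a simulation for substances that don't exist; the scatter is artificial.

The easy step comes first: each target formed costs one nucleophile, so the early rise of target in a run gives an estimate of how fast nucleophile is spent.

| setting | cedar | oak | amber | ochre | green |
|---|---|---|---|---|---|
| solid electrophile | 0.070 M | 0.070 M | 0.070 M | 0.070 M | 0.070 M |
| nucleophile | 0.80 equiv | 0.80 equiv | 0.800 equiv | 0.800 equiv | 0.800 equiv |
| free base | 0.86 equiv | 2.6 equiv | 1.50 equiv | 2.20 equiv | 3.40 equiv |
| remark | run made earlier | run made earlier |  |  |  |
| time |  |  | 10 h | 10 h | 10 h |

| run | time / h | solid electrophile / % | target / % |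
|---|---|---|---|
| cedar | 0.333 | 92.6 | 4.8 |
| cedar | 1.00 | 80.5 | 15.7 |
| cedar | 2.00 | 62.2 | 30.6 |
| cedar | 2.50 | 53.7 | 38.6 |
| cedar | 4.00 | 31.6 | 55.1 |
| cedar | 5.00 | 19.9 | 62.6 |
| oak | 0.417 | 91.5 | 5.1 |
| oak | 0.667 | 86.6 | 9.9 |
| oak | 1.00 | 79.1 | 15.5 |
| oak | 2.00 | 62.1 | 32.0 |
| oak | 3.00 | 45.2 | 48.0 |
| oak | 5.00 | 17.5 | 65.8 |

(each reading ± 0.5 percentage points)

- at the start none of the solid electrophile is in solution
- what has only dissolved of solid electrophile counts as not reacted

- part of the solid electrophile that has reacted (what has only dissolved counts as not reacted) at the end, amber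
- part of the solid electrophile that has reacted (what has only dissolved counts as not reacted) at the end, ochre
- part of the solid electrophile that has reacted (what has only dissolved counts as not reacted) at the end, green
- what raising the equivalents of free base from its lowest to its highest value here does to the part of the solid electrophile that has reacted (what has only dissolved counts as not reacted) (changes below 5 percentage points count as none) (it rises / no change / it falls)

In the cedar run, target climbs from 4.8% at 0.333 h to 38.6% at 2.50 h, a steady 0.156 h⁻¹ as a fraction of the charge. So straight a line suggests zero order: dissolution as the rate-limiting step, with c(electrophile) roughly level. Free base shows no hand in it: at 2.00 h, cedar with 0.86 equiv holds 62.2% of solid and oak with 2.6 equiv holds 62.1%. A charge of 0.800 equiv lasts 5.13 h at this rate; this is the nucleophile lifetime, charge over steady rate of target formation. The second time is the asked 10 h, twice that lifetime. This reckoning gives a time, not a percentage, and it expects no effect of free base. The percentages hang on what becomes of the gap between solid lost and target, 17.5% at 5.00 h in cedar: waiting in solution, or reacted.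

The forecast gives amber 79%, ochre 79% and green 79%, each with a range from 75% to 81%, and no change. Its ground: “The nucleophile at 0.80 equiv is limiting, so conversion caps at 80%.”

The flasks give amber 92.5%, ochre 92.6% and green 92.6%, above that range, and the trend is no change, a change of 0.12 percentage points.

    solid electrophile ⇌ electrophile, rate k1*(cs1 - [electrophile]) while solid is left; crystals form when [electrophile] > cs1 (solubility = 15.0 mM, k = 3.00 × 10⁻⁴ s⁻¹)
    electrophile + target → side product (k = 9.70 × 10⁻⁴ M⁻¹ s⁻¹)
    nucleophile + acid set free ⇌ protonated nucleophile, settled at all times (K = 650 M⁻¹)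
    acid set free + free base ⇌ salt of the base (K = 1800 M⁻¹, k = 0.540 M⁻¹ s⁻¹)
    electrophile + nucleophile → acid set free + target (k = 0.0290 M⁻¹ s⁻¹)

In amber, nucleophile falls under 2% of its charge at 7.33 h, later than the reckoned lifetime of 5.13 h, and 0.48% of its charge stands unbound at 10.0 h. At that time the step with nucleophile uses electrophile at 0.17 of the rate of the step with target, and side product stands at 26.0%, a figure counting both electrophile units it holds. The neighbour flask, amber with 0.200 equiv of nucleophile, has a reckoned lifetime of 1.28 h against 10 h; computed, 26.3% of its solid electrophile has reacted, with unbound nucleophile at 0% of its charge and side product at 12.7%.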